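A ratio of two rates is what this flask needs: how much faster J is made at one time than at twice that time.

| setting | south-west | south | flask |
|---|---|---|---|
| L | 0.70 M | 1 M | 1.4 M |
| E | 1.54 M | 1.54 M | 1.54 M |
| Q | 2 mM | 2 mM | 2.0 mM |
| remark | run made earlier | run made earlier |  |

| run | time / s | J / % | L / % |
|---|---|---|---|
| south-west | 10.0 | 7.0 | 63.2 |
| south-west | 25.0 | 17.0 | 48.9 |
| south-west | 50.0 | 26.5 | 38.8 |
| south-west | 80.0 | 33.0 | 33.1 |
| south | 10.0 | 5.2 | 65.1 |
| south | 25.0 | 12.7 | 52.2 |
| south | 50.0 | 19.2 | 44.5 |
| south | 80.0 | 24.6 | 39.6 |

(scatter of a reading: 0.5 percentage points)

- apparent order in E when 50 % of the L are converted (percent change of the rate of making J for one percent more E charged)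
- factor on the rate of making J when 50 % of the L are converted if Q is charged twice over

- the numbers in the tables scatter with a standard deviation of 0.5 percentage points
- no earlier run changes the charge of Q; that part of a forecast is a guess
- no earlier run changes the charge of E; that part of a forecast is a guess

L is the substrate, Q the catalyst, E the reagent and J the product. The south run has half of its L converted near 25.0 s, and its charge of L lies closer to the flask's than the south-west charge does, so we take it as the stand-in for the flask and read the rate over the intervals on either side of that reading. Their middles lie about a factor of 2 apart in time. The earlier rate over the later rate is the clock factor f, here a reading with the scatter of its points: 1.92. The south-west run reads 1.75.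

For doubled Q in the flask, our bound from below assumes a rate proportional to Q with no slowing: 2. Our bound from above grants 2 times the whole fall in the south run, first interval over last: 5.78. To tighten it, we put the first answer back in. A doubled rate reaches the same conversion in about half the time, and at that earlier time we take the rate to be higher by f. So we commit to 2 times f, 3.85. No run varies E, so we reckon no order in E.

The forecast puts the doubling factor at 2, between 1.5 and 2.6, saying “Reaching 50 % sooner means less decay”, and the order in E at 0.7, between 0 and 1.2.

The flask gives an order in E of 0.74 and a doubling factor of 3.82, when 50 % of its L is converted, at 0.740 min.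

    2 E → X (k = 0.0250 M⁻¹ s⁻¹)
    E + Z → Q + J (k = 5.10 M⁻¹ s⁻¹)
    L + Q ⇌ Q + G (K = 1.30, k = 54.0 M⁻¹ s⁻¹)
    Q + G ⇌ Z (K = 52.0 M⁻¹, k = 39.0 M⁻¹ s⁻¹)

Halving the flask's factor gives it a clock factor of 1.91. In the flask E falls from 49.0 % of its charge at 0.200 min to 12.9 % at 1.00 min, and it ends as the limiting reagent, with 0 % left at 20.0 min and L still at 31.9 %. At 0.144 min the flask uses E to make X faster than it uses E to make J, by a factor of 6.0. In the same flask run without the step to X, the order in Q at this conversion falls from 2.2 to 1.0, a rate proportional to Q, which puts f near 1.00.

The readings are simulated on assumed constants; noise was put on by code.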